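**Retrosynthetic overview**

1. Target 9 is gallocatechin-(4α→8)-catechin-(4α→8)-catechin. Both C4–C8 interflavan bonds are cut, and both are made on fully unprotected polyphenols in water.
2. Upper bond: the C4 cation / quinone methide 8 of leucodelphinidin 7 (NaBH4-reduced dihydromyricetin 6) plus C8 of the upper unit of free procyanidin B3 5.
3. Lower bond: the C4 cation / quinone methide 4 of leucocyanidin 3 (NaBH4-reduced taxifolin 1) plus C8 of catechin 2.
4. Rings: all nine rings arrive intact in 1, 2 and 6, their C-rings having been closed by the plants' own chalcone→flavanone oxa-Michael step. No ring is formed or opened in the flask; the units are joined in the biosynthetic order bottom (starter) → middle → top.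

Assumption: (+)-catechin, (+)-taxifolin and (+)-dihydromyricetin (ampelopsin) are taken as cheap, commercial, enantiopure plant products sold in bulk.

**Route**

Step 1
Reactants: 1 (+)-taxifolin; 2 (+)-catechin
Product: 5 procyanidin B3 (catechin-(4α→8)-catechin), via leucocyanidin 3 (not isolated), via cyanidin-type quinone methide 4 (not isolated)
Conditions: NaBH4 (5 equiv), EtOH, N2, rt, 1 h; then 2 (4 equiv), degassed H2O, AcOH to pH 5, rt, 2 h; EtOAc extraction, Sephadex LH-20 (EtOH)
Reagents that add atoms: none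
Why: Hydride reduction of the C4 ketone gives the flavan-3,4-diol 3, whose benzylic 4-OH ionises at pH 5 to the cation / quinone methide 4, which is captured in a biomimetic Friedel–Crafts (electrophilic aromatic substitution) chain extension by the more nucleophilic, less hindered C8 of catechin; the new C4 centre is set 3,4-trans (4α) by attack anti to the 3-OH of the 2,3-trans half-chair cation, C2 and C3 of both units come unchanged from 1 and 2, and the excess of 2 (recovered) suppresses further extension of 5.

Step 2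
Reactants: 6 (+)-dihydromyricetin; 5 procyanidin B3
Product: 9 gallocatechin-(4α→8)-catechin-(4α→8)-catechin, via leucodelphinidin 7 (not isolated), via delphinidin-type quinone methide 8 (not isolated)
Conditions: NaBH4 (5 equiv), degassed EtOH, N2, rt, 1 h; then 5 (3 equiv), degassed H2O, AcOH to pH 5, rt, 2 h; Sephadex LH-20 (EtOH→EtOH/MeOH), then prep. C18 HPLC (H2O/MeCN, 0.1% HCO2H)
Reagents that add atoms: none
Why: The same carbonyl reduction / ionisation sequence gives the gallocatechin C4 cation 8, and the biomimetic Friedel–Crafts chain extension goes mainly to C8 of the upper unit of 5, the only free C8 (the lower C8 is substituted and both C6 positions are intrinsically less reactive); attack anti to the 3-OH of the 2,3-trans cation sets the new upper C4 as 4α (3,4-trans), and the existing interflavan bond and all existing stereocentres are stable at pH 5 and room temperature (excess 5 is recovered).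

Expected yields are low to moderate: roughly 25–30% for step 1 based on 1, and roughly 10–15% for step 2 based on 6. These are estimates from the behaviour of this reaction class, not measured values.

**Compound list**

1 | (+)-taxifolin, (2R,3R)-2-(3,4-dihydroxyphenyl)-3,5,7-trihydroxychroman-4-one | Oc1cc(O)c2c(c1)O[C@H](c1ccc(O)c(O)c1)[C@@H](O)C2=O | starting material
2 | (+)-catechin, (2R,3S)-2-(3,4-dihydroxyphenyl)chromane-3,5,7-triol | Oc1cc(O)c2c(c1)O[C@H](c1ccc(O)c(O)c1)[C@@H](O)C2 | starting material
3 | leucocyanidin, 2,3-trans-3,4-trans, (2R,3S,4R)-2-(3,4-dihydroxyphenyl)chromane-3,4,5,7-tetrol (major 4-epimer; the 4S epimer converges on 4) | Oc1cc(O)c2c(c1)O[C@H](c1ccc(O)c(O)c1)[C@@H](O)[C@@H]2O | intermediate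
4 | cyanidin-type quinone methide, (2R,3S)-2-(3,4-dihydroxyphenyl)-3,5-dihydroxy-2,3-dihydro-7H-chromen-7-one (neutral form of the C4 cation) | O=C1C=C(O)C2=C[C@H](O)[C@@H](c3ccc(O)c(O)c3)OC2=C1 | intermediate
5 | procyanidin B3, (+)-catechin-(4α→8)-(+)-catechin; upper unit (2R,3S,4S), lower unit (2R,3S) | Oc1cc(O)c2c(c1)O[C@H](c1ccc(O)c(O)c1)[C@@H](O)[C@@H]2c1c(O)cc(O)c2c1O[C@H](c1ccc(O)c(O)c1)[C@@H](O)C2 | intermediate
6 | (+)-dihydromyricetin (ampelopsin), (2R,3R)-3,5,7-trihydroxy-2-(3,4,5-trihydroxyphenyl)chroman-4-one | Oc1cc(O)c2c(c1)O[C@H](c1cc(O)c(O)c(O)c1)[C@@H](O)C2=O | starting material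
7 | leucodelphinidin, 2,3-trans-3,4-trans, (2R,3S,4R)-2-(3,4,5-trihydroxyphenyl)chromane-3,4,5,7-tetrol (major 4-epimer; the 4S epimer converges on 8) | Oc1cc(O)c2c(c1)O[C@H](c1cc(O)c(O)c(O)c1)[C@@H](O)[C@@H]2O | intermediate
8 | delphinidin-type quinone methide, (2R,3S)-3,5-dihydroxy-2-(3,4,5-trihydroxyphenyl)-2,3-dihydro-7H-chromen-7-one (neutral form of the C4 cation) | O=C1C=C(O)C2=C[C@H](O)[C@@H](c3cc(O)c(O)c(O)c3)OC2=C1 | intermediate
9 | gallocatechin-(4α→8)-catechin-(4α→8)-catechin; upper unit (2R,3S,4S), middle unit (2R,3S,4R), lower unit (2R,3S); all units 2,3-trans, both linkages 3,4-trans | Oc1cc(O)c2c(c1)O[C@H](c1cc(O)c(O)c(O)c1)[C@@H](O)[C@@H]2c1c(O)cc(O)c2c1O[C@H](c1ccc(O)c(O)c1)[C@@H](O)[C@@H]2c1c(O)cc(O)c2c1O[C@H](c1ccc(O)c(O)c1)[C@@H](O)C2 | target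

**Totals**

Total step count: 2. Longest linear sequence: 2 (1 → 5 → 9).

**Steps most likely to fail**

The route has only two steps, so step 2 is entered twice, once for each of its stages.

Risk 1 – step 2, C–C bond-forming stage. Nucleophile 5 offers three free A-ring positions (upper C8, upper C6, lower C6), so regioisomeric and 4β trimers and tetramers can erode yield and make the isolation hard.

Risk 2 – step 2, generation and survival of 7. The pyrogallol ring autoxidises in the basic borohydride solution, and 7 can self-condense through its own C8 before it meets 5.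

Risk 3 – step 1. B3 may be contaminated by the 4α→6 isomer and 4β epimer, or the yield may be too low to supply 5 in the excess that step 2 needs. Fallback (protected units and Lewis-acid coupling): it sets out from 2. Benzylation (BnBr, K2CO3, DMF) gives 5,7,3′,4′-tetra-O-benzylcatechin F1. Part of F1 is oxidised at C4 with DDQ in CH2Cl2 in the presence of 2-ethoxyethanol to give 5,7,3′,4′-tetra-O-benzyl-4-(2-ethoxyethoxy)catechin F2. TMSOTf-catalysed coupling of F2 with excess F1 (CH2Cl2, −78 °C) gives octa-O-benzylprocyanidin B3 F3. Hydrogenolysis (H2, Pd(OH)2/C, THF/MeOH/H2O) comes back to the route at 5.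

**Further compounds**

F1 | step 1 | 5,7,3′,4′-tetra-O-benzyl-(+)-catechin | c3ccccc3COc1cc(OCc3ccccc3)c2c(c1)O[C@H](c1ccc(OCc3ccccc3)c(OCc3ccccc3)c1)[C@@H](O)C2
F2 | step 1 | 5,7,3′,4′-tetra-O-benzyl-4-(2-ethoxyethoxy)catechin (4β drawn; the C4 configuration is lost on ionisation) | c3ccccc3COc1cc(OCc3ccccc3)c2c(c1)O[C@H](c1ccc(OCc3ccccc3)c(OCc3ccccc3)c1)[C@@H](O)[C@H]2OCCOCC
F3 | step 1 | octa-O-benzylprocyanidin B3 (all eight phenols benzylated, both 3-OH free) | c3ccccc3COc1cc(OCc3ccccc3)c2c(c1)O[C@H](c1ccc(OCc3ccccc3)c(OCc3ccccc3)c1)[C@@H](O)[C@@H]2c1c(OCc3ccccc3)cc(OCc3ccccc3)c2c1O[C@H](c1ccc(OCc3ccccc3)c(OCc3ccccc3)c1)[C@@H](O)C2
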